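## Retrosynthetic overview

1. The C5 acrylic acid is cut by a Heck disconnection (aryl bromide + acrylic acid) and the coumarate by a Mitsunobu disconnection (primary alcohol + free p‑coumaric acid).
2. The 5‑bromo‑2,3‑dihydrobenzofuran comes from an intramolecular inverse‑demand Diels–Alder/retro‑Diels–Alder (−N2) of a 3‑bromo‑6‑(homopropargyloxy)pyridazine. This one event forms the benzene ring and the dihydrofuran ring together and is the only ring‑forming step.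
3. The pyridazinyl ether comes from SNAr of 3,6‑dibromopyridazine with a syn homopropargylic alcohol; the carbinol C–O bond is kept, so it becomes C2 of the ring.
4. The alcohol comes from Felkin‑selective addition of allenyltributylstannane to the silyl‑protected Roche aldehyde, made from methyl (S)‑3‑hydroxy‑2‑methylpropanoate. The bought stereocentre becomes the side‑chain CH(CH3) and controls C2.

Assumption: the target SMILES is read as (2S) at the ring carbon and (S) at the side‑chain carbon (methyl and ring oxygen syn in the zigzag drawing); every reagent not made below is taken as bought.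

## Route

Step 1
Reactants: 1 methyl (S)‑3‑hydroxy‑2‑methylpropanoate (Roche ester); 2 triisopropylsilyl chloride
Product: 3 methyl (S)‑2‑methyl‑3‑[(triisopropylsilyl)oxy]propanoate
Conditions: TIPSCl (1.1 eq), imidazole (2 eq), DMF, 0 °C → rt
Reagents that add atoms: triisopropylsilyl chloride (2), CC(C)[Si](Cl)(C(C)C)C(C)C
Why: Imidazole‑mediated silylation of the primary alcohol gives a bulky, non‑chelating silyl ether that tolerates base, heat and Pd and resists O→O migration; the stereocentre is not touched.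

Step 2
Reactants: 3 methyl (S)‑2‑methyl‑3‑[(triisopropylsilyl)oxy]propanoate
Product: 4 (S)‑2‑methyl‑3‑[(triisopropylsilyl)oxy]propanal
Conditions: DIBAL‑H (1.1 eq), CH2Cl2, −78 °C; MeOH quench, aq. Rochelle salt; crude aldehyde used cold and at once
Reagents that add atoms: none
Why: Partial ester reduction with one equivalent of DIBAL‑H at −78 °C stops at the aldehyde oxidation level, and immediate use of the crude aldehyde avoids epimerisation of the α‑stereocentre.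

Step 3
Reactants: 4 (S)‑2‑methyl‑3‑[(triisopropylsilyl)oxy]propanal; 5 allenyltributylstannane
Product: 6 (2S,3S)‑2‑methyl‑1‑[(triisopropylsilyl)oxy]hex‑5‑yn‑3‑ol
Conditions: allenylSnBu3 (1.3 eq), BF3·OEt2 (1.2 eq), CH2Cl2, −78 °C; aq. NaHCO3/KF work‑up; minor anti epimer removed on silica
Reagents that add atoms: allenyltributylstannane (5), CCCC[Sn](CCCC)(CCCC)C=C=C
Why: Lewis‑acid‑promoted SE2′ propargylation through an open transition state; with monodentate BF3 and a non‑chelating silyl ether the addition follows Felkin–Anh control by the bought methyl stereocentre and gives the 2,3‑syn (3S) alcohol, expected dr about 5–10:1.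

Step 4
Reactants: 6 (2S,3S)‑2‑methyl‑1‑[(triisopropylsilyl)oxy]hex‑5‑yn‑3‑ol; 7 3,6‑dibromopyridazine
Product: 8 3‑bromo‑6‑{[(2S,3S)‑2‑methyl‑1‑[(triisopropylsilyl)oxy]hex‑5‑yn‑3‑yl]oxy}pyridazine
Conditions: NaH (1.1 eq) added to 6 + 7 (1.2 eq), THF, 0 °C → rt
Reagents that add atoms: 3,6‑dibromopyridazine (7), Brc1ccc(Br)nn1
Why: NaH‑mediated SNAr of the secondary alcohol on the electron‑poor dihalodiazine; the carbinol C–O bond is not broken so C3 keeps its configuration, and the first alkoxy group deactivates the ring toward a second substitution.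

Step 5
Reactants: 8 3‑bromo‑6‑{[(2S,3S)‑2‑methyl‑1‑[(triisopropylsilyl)oxy]hex‑5‑yn‑3‑yl]oxy}pyridazine
Product: 10 (2S)‑5‑bromo‑2‑[(2S)‑1‑[(triisopropylsilyl)oxy]propan‑2‑yl]‑2,3‑dihydro‑1‑benzofuran, via diazabicyclo[2.2.2]octatriene cycloadduct 9 (not isolated)
Conditions: 1,2‑dichlorobenzene (0.02 M), BHT (cat.), sealed tube, 200 °C, 12–24 h
Reagents that add atoms: none
Why: Intramolecular inverse‑electron‑demand Diels–Alder of the tethered alkyne across C3/C6 of the pyridazine, then retro‑Diels–Alder loss of N2, builds the benzene and dihydrofuran rings at once; the tether fixes the regiochemistry so Br ends para to oxygen (C5), and neither stereocentre is involved.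

Step 6
Reactants: 10 (2S)‑5‑bromo‑2‑[(2S)‑1‑[(triisopropylsilyl)oxy]propan‑2‑yl]‑2,3‑dihydro‑1‑benzofuran
Product: 11 (2S)‑2‑[(2S)‑5‑bromo‑2,3‑dihydro‑1‑benzofuran‑2‑yl]propan‑1‑ol
Conditions: TBAF (1.2 eq), THF, 0 °C → rt
Reagents that add atoms: none
Why: Fluoride‑driven desilylation of the primary silyl ether; the aryl bromide and the cyclic aryl ether are inert.

Step 7
Reactants: 11 (2S)‑2‑[(2S)‑5‑bromo‑2,3‑dihydro‑1‑benzofuran‑2‑yl]propan‑1‑ol; 12 (E)‑3‑(4‑hydroxyphenyl)prop‑2‑enoic acid (p‑coumaric acid)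
Product: 13 (2S)‑2‑[(2S)‑5‑bromo‑2,3‑dihydro‑1‑benzofuran‑2‑yl]propyl (E)‑3‑(4‑hydroxyphenyl)prop‑2‑enoate
Conditions: 12 (1.2 eq), PPh3 (1.3 eq), DIAD (1.3 eq, slow addition), THF, 0 °C → rt
Reagents that add atoms: p‑coumaric acid (12), OC(=O)/C=C/c1ccc(O)cc1
Why: Mitsunobu esterification at the primary carbinol; the carboxylic acid (pKa about 4.5) is the pronucleophile well ahead of the phenol (pKa about 9–10), so no phenol protection is needed, and no stereocentre is at the reacting carbon.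

Step 8
Reactants: 13 (2S)‑2‑[(2S)‑5‑bromo‑2,3‑dihydro‑1‑benzofuran‑2‑yl]propyl (E)‑3‑(4‑hydroxyphenyl)prop‑2‑enoate; 14 acrylic acid
Product: 15 (E)‑3‑{(2S)‑2‑[(2S)‑1‑{[(E)‑3‑(4‑hydroxyphenyl)prop‑2‑enoyl]oxy}propan‑2‑yl]‑2,3‑dihydro‑1‑benzofuran‑5‑yl}prop‑2‑enoic acid (target)
Conditions: 14 (3 eq), Pd(OAc)2 (5 mol %), P(o‑tol)3 (10 mol %), Et3N (4 eq), DMF, 90 °C; 1 M HCl work‑up
Reagents that add atoms: acrylic acid (14), C=CC(=O)O
Why: Mizoroki–Heck coupling of the aryl bromide with the monosubstituted, unhindered acrylic acid gives the (E)‑cinnamic acid by syn insertion/syn β‑hydride elimination; the 1,2‑disubstituted coumarate alkene reacts much more slowly, and the ester and free phenol tolerate the conditions.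

## Compound list

1 | methyl (S)‑3‑hydroxy‑2‑methylpropanoate (Roche ester) | C[C@@H](CO)C(=O)OC | starting material
2 | triisopropylsilyl chloride | CC(C)[Si](Cl)(C(C)C)C(C)C | starting material
3 | methyl (S)‑2‑methyl‑3‑[(triisopropylsilyl)oxy]propanoate | C[C@@H](CO[Si](C(C)C)(C(C)C)C(C)C)C(=O)OC | intermediate
4 | (S)‑2‑methyl‑3‑[(triisopropylsilyl)oxy]propanal | C[C@@H](CO[Si](C(C)C)(C(C)C)C(C)C)C=O | intermediate
5 | allenyltributylstannane | CCCC[Sn](CCCC)(CCCC)C=C=C | starting material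
6 | (2S,3S)‑2‑methyl‑1‑[(triisopropylsilyl)oxy]hex‑5‑yn‑3‑ol | C[C@@H](CO[Si](C(C)C)(C(C)C)C(C)C)[C@@H](O)CC#C | intermediate
7 | 3,6‑dibromopyridazine | Brc1ccc(Br)nn1 | starting material
8 | 3‑bromo‑6‑{[(2S,3S)‑2‑methyl‑1‑[(triisopropylsilyl)oxy]hex‑5‑yn‑3‑yl]oxy}pyridazine | C[C@@H](CO[Si](C(C)C)(C(C)C)C(C)C)[C@@H](Oc1ccc(Br)nn1)CC#C | intermediate
9 | diazabicyclo[2.2.2]octatriene cycloadduct (bridgehead Br, fused tetrahydrofuran; bridgehead epimers, not isolated) | C[C@@H](CO[Si](C(C)C)(C(C)C)C(C)C)[C@@H]1CC2=CC3(Br)C=CC2(O1)N=N3 | intermediate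
10 | (2S)‑5‑bromo‑2‑[(2S)‑1‑[(triisopropylsilyl)oxy]propan‑2‑yl]‑2,3‑dihydro‑1‑benzofuran | C[C@@H](CO[Si](C(C)C)(C(C)C)C(C)C)[C@@H]1Cc2cc(Br)ccc2O1 | intermediate
11 | (2S)‑2‑[(2S)‑5‑bromo‑2,3‑dihydro‑1‑benzofuran‑2‑yl]propan‑1‑ol | C[C@@H](CO)[C@@H]1Cc2cc(Br)ccc2O1 | intermediate
12 | (E)‑3‑(4‑hydroxyphenyl)prop‑2‑enoic acid (p‑coumaric acid) | OC(=O)/C=C/c1ccc(O)cc1 | starting material
13 | (2S)‑2‑[(2S)‑5‑bromo‑2,3‑dihydro‑1‑benzofuran‑2‑yl]propyl (E)‑3‑(4‑hydroxyphenyl)prop‑2‑enoate | C[C@@H](COC(=O)/C=C/c1ccc(O)cc1)[C@@H]1Cc2cc(Br)ccc2O1 | intermediate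
14 | acrylic acid | C=CC(=O)O | starting material
15 | (E)‑3‑{(2S)‑2‑[(2S)‑1‑{[(E)‑3‑(4‑hydroxyphenyl)prop‑2‑enoyl]oxy}propan‑2‑yl]‑2,3‑dihydro‑1‑benzofuran‑5‑yl}prop‑2‑enoic acid | C[C@@H](COC(=O)/C=C/c1ccc(O)cc1)[C@@H]1Cc2cc(/C=C/C(=O)O)ccc2O1 | target

## Step count and risks

Total step count: 8. Longest linear sequence: 8 steps (1 → 15).

Steps most likely to fail:

**Step 3 (Felkin selectivity of the propargylation).** If the syn:anti ratio is poor, the fallback sets out from 4 and comes back at 6. Aldehyde 4 is propargylated without relying on facial bias (propargyl bromide, Zn, THF/aq. NH4Cl) and the epimers are separated. The unwanted anti epimer (2S,3R)‑2‑methyl‑1‑[(triisopropylsilyl)oxy]hex‑5‑yn‑3‑ol F1 is inverted by a Mitsunobu reaction (4‑nitrobenzoic acid, PPh3, DIAD, toluene) to (2S,3S)‑2‑methyl‑1‑[(triisopropylsilyl)oxy]hex‑5‑yn‑3‑yl 4‑nitrobenzoate F2. Methanolysis (K2CO3, MeOH) then gives 6, so C3 is set by SN2 inversion instead of by addition selectivity.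

**Step 5 (thermal cycloaddition/N2 extrusion).** If the alkoxy‑substituted diazine is too unreactive or the ether decomposes at 200 °C, the fallback sets out from 4 and comes back at 10, closing the ring by C–O bond formation instead. 5‑Bromo‑2‑fluorobenzyl bromide and Mg (Et2O, 0 °C) give (5‑bromo‑2‑fluorobenzyl)magnesium bromide F3. Felkin addition of this to 4 at −78 °C gives (2S,3S)‑1‑(5‑bromo‑2‑fluorophenyl)‑3‑methyl‑4‑[(triisopropylsilyl)oxy]butan‑2‑ol F4 after removal of the minor epimer. Intramolecular SNAr of the alkoxide on the ortho fluoride (KOtBu, THF/DMF, 65–80 °C, 5‑exo, retention at the carbinol) gives 10.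

**Step 8 (Heck coupling with free acrylic acid beside the coumarate alkene and free phenol).** If chemoselectivity or isolation of the acid fails, the fallback sets out from 10 and comes back at 15, putting the Heck before the coumaroylation and masking the acid.
- 10 and tert‑butyl acrylate (Pd(OAc)2, P(o‑tol)3, Et3N, DMF, 100 °C) give tert‑butyl (E)‑3‑{(2S)‑2‑[(2S)‑1‑[(triisopropylsilyl)oxy]propan‑2‑yl]‑2,3‑dihydro‑1‑benzofuran‑5‑yl}prop‑2‑enoate F5.
- TBAF gives tert‑butyl (E)‑3‑{(2S)‑2‑[(2S)‑1‑hydroxypropan‑2‑yl]‑2,3‑dihydro‑1‑benzofuran‑5‑yl}prop‑2‑enoate F6.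
- Mitsunobu esterification with 12 gives tert‑butyl (E)‑3‑{(2S)‑2‑[(2S)‑1‑{[(E)‑3‑(4‑hydroxyphenyl)prop‑2‑enoyl]oxy}propan‑2‑yl]‑2,3‑dihydro‑1‑benzofuran‑5‑yl}prop‑2‑enoate F7.
- TFA/CH2Cl2 at 0 °C → rt cleaves the tert‑butyl ester to give 15.

## Further compounds

F1 | step 3 | (2S,3R)‑2‑methyl‑1‑[(triisopropylsilyl)oxy]hex‑5‑yn‑3‑ol | C[C@@H](CO[Si](C(C)C)(C(C)C)C(C)C)[C@H](O)CC#C
F2 | step 3 | (2S,3S)‑2‑methyl‑1‑[(triisopropylsilyl)oxy]hex‑5‑yn‑3‑yl 4‑nitrobenzoate | C[C@@H](CO[Si](C(C)C)(C(C)C)C(C)C)[C@@H](OC(=O)c1ccc(cc1)[N+](=O)[O-])CC#C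
F3 | step 5 | (5‑bromo‑2‑fluorobenzyl)magnesium bromide | Fc1ccc(Br)cc1C[Mg]Br
F4 | step 5 | (2S,3S)‑1‑(5‑bromo‑2‑fluorophenyl)‑3‑methyl‑4‑[(triisopropylsilyl)oxy]butan‑2‑ol | C[C@@H](CO[Si](C(C)C)(C(C)C)C(C)C)[C@@H](O)Cc1cc(Br)ccc1F
F5 | step 8 | tert‑butyl (E)‑3‑{(2S)‑2‑[(2S)‑1‑[(triisopropylsilyl)oxy]propan‑2‑yl]‑2,3‑dihydro‑1‑benzofuran‑5‑yl}prop‑2‑enoate | C[C@@H](CO[Si](C(C)C)(C(C)C)C(C)C)[C@@H]1Cc2cc(/C=C/C(=O)OC(C)(C)C)ccc2O1
F6 | step 8 | tert‑butyl (E)‑3‑{(2S)‑2‑[(2S)‑1‑hydroxypropan‑2‑yl]‑2,3‑dihydro‑1‑benzofuran‑5‑yl}prop‑2‑enoate | C[C@@H](CO)[C@@H]1Cc2cc(/C=C/C(=O)OC(C)(C)C)ccc2O1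
F7 | step 8 | tert‑butyl (E)‑3‑{(2S)‑2‑[(2S)‑1‑{[(E)‑3‑(4‑hydroxyphenyl)prop‑2‑enoyl]oxy}propan‑2‑yl]‑2,3‑dihydro‑1‑benzofuran‑5‑yl}prop‑2‑enoate | C[C@@H](COC(=O)/C=C/c1ccc(O)cc1)[C@@H]1Cc2cc(/C=C/C(=O)OC(C)(C)C)ccc2O1
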